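**Retrosynthetic overview**

1. Numbering used throughout: ring C1 (C=O), C2 (bears CH2O), C3 (=CH), C4 (CH2), C5 (stereocentre), C6 (CH2); side chain C1′–C7′ (hepta-1,4-dien-2-yl). Both isobutyrates go on last, at the two primary hydroxyls of a triol.
2. Key disconnection: ring bonds C3–C4 and C1–C2 lead back to a 3-substituted cyclobutanone plus Me3Si–C≡C–CH2OTBS (nickel-catalysed C–C activation, formal [4+2]). The cyclobutanone C1–C4 bond is not in the target; it is there on purpose and is cleaved in the key step, whose ring-closing event is C3–C4 bond formation.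
3. Enabling feature: C5 is a CH flanked by the two ring CH2 groups C4 and C6, which are 1,3-related across the C1 carbonyl. Tying C4 to C1 gives a strained four-membered ketone in which C1–C4 and C1–C6 are diastereotopic, so ligand-controlled cleavage of C1–C4 sets C5. The cis C2–CH2O/C3 relationship in the enone lets a regiocontrolling SiMe3 on C3 be removed afterwards by a 1,4-Brook shift.
4. Side chain: the 2-substituted (E)-1,4-diene comes from 3-ethynylcyclobutanone and a homoallylic bis-silyl ether by ruthenium-catalysed Alder-ene coupling; the tertiary carbinol centre comes from (S)-2-methylglycidol.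
5. Ring order: the four-membered ring is bought (as a ketal ester); the six-membered ring is the only ring formed (step 7).

Key step: step 7

Remark: the sense of induction of the nickel/phosphoramidite catalyst cannot be predicted with confidence; the route assumes that one ligand antipode, found in a short screen, cleaves the ring bond that leads to the required C5 configuration (the other antipode would give the C5 epimer).

**Route**

Step 1
Reactants: 1 (S)-2-methylglycidol
Product: 2 (2R)-2-methylpent-4-ene-1,2-diol
Conditions: CH2=CHMgBr (3 equiv), CuI (10 mol %), THF, −30 → 0 °C; aq. NH4Cl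
Reagents that add atoms: vinylmagnesium bromide, C=C[Mg]Br
Why: Copper-catalysed Grignard opening of the epoxide (SN2 at the unsubstituted CH2) leaves the tertiary carbinol centre untouched, so the spatial arrangement of 1 is carried into 2 (the descriptor changes from S to R only through CIP priorities), and the degenerate Payne rearrangement of the alkoxide returns the same enantiomer.

Step 2
Reactants: 2 (2R)-2-methylpent-4-ene-1,2-diol
Product: 3 (4R)-4-methyl-4,5-bis(triethylsilyloxy)pent-1-ene
Conditions: Et3SiOTf (2.4 equiv), 2,6-lutidine, CH2Cl2, −78 → 0 °C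
Reagents that add atoms: triethylsilyl trifluoromethanesulfonate, CC[Si](CC)(CC)OS(=O)(=O)C(F)(F)F
Why: Silyl triflate/lutidine silylation is forceful enough for the tertiary hydroxyl, and masking both oxygens removes every O–H that could protonate nickel–carbon bonds in step 7 while allowing one fluoride treatment to free everything later.

Step 3
Reactants: 4 methyl 3,3-dimethoxycyclobutane-1-carboxylate
Product: 6 3-ethynyl-1,1-dimethoxycyclobutane, via 3,3-dimethoxycyclobutane-1-carbaldehyde 5 (not isolated)
Conditions: i-Bu2AlH (1.05 equiv), CH2Cl2, −78 °C; then MeOH, K2CO3, dimethyl (1-diazo-2-oxopropyl)phosphonate, −78 °C → rt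
Reagents that add atoms: dimethyl (1-diazo-2-oxopropyl)phosphonate (Ohira–Bestmann reagent), COP(=O)(OC)C(=[N+]=[N-])C(C)=O
Why: Half-reduction of the ester to the aldehyde (stable aluminate at −78 °C) followed in the same flask by Ohira–Bestmann homologation (Seyferth–Gilbert type) should give the terminal alkyne without isolating the volatile aldehyde, the dimethyl ketal being inert to hydride and carbonate.

Step 4
Reactants: 6 3-ethynyl-1,1-dimethoxycyclobutane
Product: 7 3-ethynylcyclobutan-1-one
Conditions: 1 M aq. HCl, THF, rt; volatile product carried on as a concentrated solution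
Reagents that add atoms: water, O
Why: Acid-catalysed ketal hydrolysis is reliable for cyclobutanone dimethyl ketals and the terminal alkyne is inert to dilute acid.

Step 5
Reactants: 7 3-ethynylcyclobutan-1-one; 3 (4R)-4-methyl-4,5-bis(triethylsilyloxy)pent-1-ene
Product: 8 3-[(4E,6R)-6-methyl-6,7-bis(triethylsilyloxy)hepta-1,4-dien-2-yl]cyclobutan-1-one
Conditions: [CpRu(MeCN)3]PF6 (10 mol %), acetone, rt
Reagents that add atoms: none
Why: Ruthenium-catalysed alkene–alkyne coupling (Alder-ene reaction) via a ruthenacyclopentene and β-hydride elimination should give the branched 1,4-diene, because the α-branched alkyne substituent is placed away from the metal, and the new disubstituted alkene next to the quaternary carbon should form E; no stereocentre is involved.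

Step 6
Reactants: 9 3-(trimethylsilyl)prop-2-yn-1-ol
Product: 10 tert-butyldimethyl{[3-(trimethylsilyl)prop-2-yn-1-yl]oxy}silane
Conditions: t-BuMe2SiCl, imidazole, CH2Cl2, 0 °C → rt
Reagents that add atoms: tert-butyldimethylsilyl chloride, CC(C)(C)[Si](C)(C)Cl
Why: Standard silyl ether formation gives an aprotic propargylic ether that, unlike a propargylic ester, should not ionize on zerovalent nickel.

Step 7
Reactants: 8 3-[(4E,6R)-6-methyl-6,7-bis(triethylsilyloxy)hepta-1,4-dien-2-yl]cyclobutan-1-one; 10 tert-butyldimethyl{[3-(trimethylsilyl)prop-2-yn-1-yl]oxy}silane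
Product: 13 (5S)-2-{[(tert-butyldimethylsilyl)oxy]methyl}-5-[(4E,6R)-6-methyl-6,7-bis(triethylsilyloxy)hepta-1,4-dien-2-yl]-3-(trimethylsilyl)cyclohex-2-en-1-one, via spiro oxanickelacyclopentene 11 (not isolated), via seven-membered nickelacycle 12 (not isolated)
Conditions: Ni(cod)2 (10 mol %), BINOL-based N,N-bis(1-phenylethyl)phosphoramidite (20 mol %, one antipode), 10 (1.5 equiv), toluene, 80 °C
Reagents that add atoms: none
Why: Proposed new method: zerovalent nickel joins the C=O of 8 and the alkyne by oxidative cyclization to the spiro oxanickelacyclopentene 11 (C1–C2 bond, silicon-bearing carbon on nickel), strain-driven β-carbon elimination then cleaves one of the two diastereotopic C1–CH2 bonds of the four-membered ring to give the seven-membered nickelacycle 12, and C(sp3)–C(sp2) reductive elimination joins the freed CH2 (C4) to the silylated carbon (C3). The closest known reaction types are the achiral nickel/phosphine-catalysed intermolecular insertion of internal alkynes into 3-substituted cyclobutanones and the nickel/chiral phosphoramidite desymmetrization of 3-substituted cyclobutanones by intramolecular alkene insertion; new here is their combination, an intermolecular alkyne insertion that is diastereotopos-selective. The six-membered carbocycle is closed by reductive elimination from metallacycle 12 (ring contraction from seven to six, overall a [4+2] two-carbon ring expansion of the cyclobutanone), so no endo/exo constraint of an open-chain cyclization arises. C5 itself is not touched; it becomes a stereocentre because its two CH2 arms become different, and which C1–CH2 bond breaks in 11 is decided by the chiral ligand on nickel (catalyst control; the 6′R centre is too remote to interfere). The step needs regioselectivity (Si at C3, CH2OTBS at C2), secured by the preference of silylalkynes to place the silicon-bearing carbon on nickel in carbonyl–alkyne oxidative cyclization, and chemoselectivity for the ketone over the two unactivated side-chain alkenes, secured by the ring strain of the four-membered ketone that drives C–C cleavage. β-Hydride elimination at C5–H of 12 is the competing path and should be outrun by reductive elimination within the constrained metallacycle.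

Step 8
Reactants: 13 (5S)-2-{[(tert-butyldimethylsilyl)oxy]methyl}-5-[(4E,6R)-6-methyl-6,7-bis(triethylsilyloxy)hepta-1,4-dien-2-yl]-3-(trimethylsilyl)cyclohex-2-en-1-one
Product: 16 (5R)-5-[(4E,6R)-6,7-dihydroxy-6-methylhepta-1,4-dien-2-yl]-2-(hydroxymethyl)cyclohex-2-en-1-one, via 3-trimethylsilyl triol 14 (not isolated), via O-trimethylsilyl ether 15 (not isolated)
Conditions: Bu4NF (6 equiv), wet THF, 0 °C → rt; aq. NH4Cl
Reagents that add atoms: none
Why: Fluoride cleaves the three O–Si bonds, and the freed C2–CH2 alkoxide, held cis to the C3–SiMe3 group by the ring double bond, should take silicon off carbon through a five-membered silicate (1,4-Brook C-to-O silyl migration, the known base/fluoride protodesilylation of (Z)-γ-silyl allylic alcohols) before the resulting O–SiMe3 ether is cleaved in turn; C5 is not acidic, and its descriptor changes from S to R only because silicon leaves C3.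

Step 9
Reactants: 16 (5R)-5-[(4E,6R)-6,7-dihydroxy-6-methylhepta-1,4-dien-2-yl]-2-(hydroxymethyl)cyclohex-2-en-1-one
Product: 17 (5R)-5-[(4E,6R)-6-hydroxy-6-methyl-7-(isobutyryloxy)hepta-1,4-dien-2-yl]-2-[(isobutyryloxy)methyl]cyclohex-2-en-1-one (CNP0536801.1)
Conditions: i-PrCOCl (2.3 equiv), pyridine, CH2Cl2, −20 → 0 °C
Reagents that add atoms: isobutyryl chloride, CC(C)C(Cl)=O
Why: Chemoselective acylation with acid chloride/pyridine should esterify the two primary hydroxyls while the hindered tertiary allylic hydroxyl stays free, and low temperature without a nucleophilic catalyst protects the Morita–Baylis–Hillman-type allylic ester from SN2′ displacement.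

**Compound list**

1 | (S)-2-methylglycidol, (2S)-(2-methyloxiran-2-yl)methanol | C1[C@@](C)(O1)CO | starting material
2 | (2R)-2-methylpent-4-ene-1,2-diol | C=CC[C@@](C)(O)CO | intermediate
3 | (4R)-4-methyl-4,5-bis(triethylsilyloxy)pent-1-ene | C=CC[C@@](C)(O[Si](CC)(CC)CC)CO[Si](CC)(CC)CC | intermediate
4 | methyl 3,3-dimethoxycyclobutane-1-carboxylate | COC(=O)C1CC(OC)(OC)C1 | starting material
5 | 3,3-dimethoxycyclobutane-1-carbaldehyde | O=CC1CC(OC)(OC)C1 | intermediate
6 | 3-ethynyl-1,1-dimethoxycyclobutane | C#CC1CC(OC)(OC)C1 | intermediate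
7 | 3-ethynylcyclobutan-1-one | C#CC1CC(=O)C1 | intermediate
8 | 3-[(4E,6R)-6-methyl-6,7-bis(triethylsilyloxy)hepta-1,4-dien-2-yl]cyclobutan-1-one | C=C(C/C=C/[C@@](C)(O[Si](CC)(CC)CC)CO[Si](CC)(CC)CC)C1CC(=O)C1 | intermediate
9 | 3-(trimethylsilyl)prop-2-yn-1-ol | C[Si](C)(C)C#CCO | starting material
10 | tert-butyldimethyl{[3-(trimethylsilyl)prop-2-yn-1-yl]oxy}silane | C[Si](C)(C)C#CCO[Si](C)(C)C(C)(C)C | intermediate
11 | spiro oxanickelacyclopentene: Ni bound to O and to the SiMe3-bearing alkene carbon, spiro carbon = former carbonyl carbon of 8 (ligand on Ni omitted) | C=C(C/C=C/[C@@](C)(O[Si](CC)(CC)CC)CO[Si](CC)(CC)CC)C1CC2(C1)O[Ni]C([Si](C)(C)C)=C2CO[Si](C)(C)C(C)(C)C | intermediate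
12 | seven-membered nickelacycle Ni–C4H2–C5H–C6H2–C1(=O)–C2(CH2OTBS)=C3(SiMe3)–Ni, C5 arranged as in 13 (ligand on Ni omitted) | C=C(C/C=C/[C@@](C)(O[Si](CC)(CC)CC)CO[Si](CC)(CC)CC)[C@@H]1C[Ni]C([Si](C)(C)C)=C(CO[Si](C)(C)C(C)(C)C)C(=O)C1 | intermediate
13 | (5S)-2-{[(tert-butyldimethylsilyl)oxy]methyl}-5-[(4E,6R)-6-methyl-6,7-bis(triethylsilyloxy)hepta-1,4-dien-2-yl]-3-(trimethylsilyl)cyclohex-2-en-1-one | C=C(C/C=C/[C@@](C)(O[Si](CC)(CC)CC)CO[Si](CC)(CC)CC)[C@@H]1CC([Si](C)(C)C)=C(CO[Si](C)(C)C(C)(C)C)C(=O)C1 | intermediate
14 | (5S)-5-[(4E,6R)-6,7-dihydroxy-6-methylhepta-1,4-dien-2-yl]-2-(hydroxymethyl)-3-(trimethylsilyl)cyclohex-2-en-1-one | C=C(C/C=C/[C@@](C)(O)CO)[C@@H]1CC([Si](C)(C)C)=C(CO)C(=O)C1 | intermediate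
15 | (5R)-5-[(4E,6R)-6,7-dihydroxy-6-methylhepta-1,4-dien-2-yl]-2-{[(trimethylsilyl)oxy]methyl}cyclohex-2-en-1-one | C=C(C/C=C/[C@@](C)(O)CO)[C@@H]1CC=C(CO[Si](C)(C)C)C(=O)C1 | intermediate
16 | (5R)-5-[(4E,6R)-6,7-dihydroxy-6-methylhepta-1,4-dien-2-yl]-2-(hydroxymethyl)cyclohex-2-en-1-one | C=C(C/C=C/[C@@](C)(O)CO)[C@@H]1CC=C(CO)C(=O)C1 | intermediate
17 | (5R)-5-[(4E,6R)-6-hydroxy-6-methyl-7-(isobutyryloxy)hepta-1,4-dien-2-yl]-2-[(isobutyryloxy)methyl]cyclohex-2-en-1-one (CNP0536801.1) | C=C(C/C=C/[C@@](C)(O)COC(=O)C(C)C)[C@@H]1CC=C(COC(=O)C(C)C)C(=O)C1 | target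

**Step count and risks**

Total step count: 9. Longest linear sequence: 6 steps (4 → 6 → 7 → 8 → 13 → 16 → 17; the branch from 1 is equally long).

Steps most likely to fail:

1. Step 7 (bears the label). What may go wrong: poor discrimination between the two diastereotopic C1–CH2 bonds during β-carbon elimination, giving both C5 configurations, or β-hydride elimination from the alkyl–nickel opening the ring. Fallback with known chemistry, setting out from 8 and 10: catalyst control is given up and the annulation is run in its established achiral form (Ni(cod)2 10 mol %, PCy3 20 mol %, toluene, 100 °C). This should give 13 together with its C5 epimer (5R)-2-{[(tert-butyldimethylsilyl)oxy]methyl}-5-[(4E,6R)-6-methyl-6,7-bis(triethylsilyloxy)hepta-1,4-dien-2-yl]-3-(trimethylsilyl)cyclohex-2-en-1-one F1. The mixture is taken through the fluoride treatment of step 8 to 16 and the epimeric triol (5S)-5-[(4E,6R)-6,7-dihydroxy-6-methylhepta-1,4-dien-2-yl]-2-(hydroxymethyl)cyclohex-2-en-1-one F2. Because the 6′R centre is fixed, the two triols are diastereomers; they are separated by preparative HPLC on a chiral stationary phase, and the route is rejoined at 16.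

2. Step 8. What may go wrong: the C-to-O silyl migration stalls after O-desilylation so that the C3–Si bond survives, or the enone degrades under basic fluoride on prolonged exposure. Fallback, setting out from 8: the silicon placeholder is changed to one that fluoride removes from carbon on its own. Commercial tert-butyldimethyl(prop-2-yn-1-yloxy)silane is lithiated (n-BuLi, THF, −78 °C) and silylated with benzylchlorodimethylsilane to give benzyl{3-[(tert-butyldimethylsilyl)oxy]prop-1-yn-1-yl}dimethylsilane F3. Annulation of F3 with 8 under the step 7 conditions should give (5S)-3-(benzyldimethylsilyl)-2-{[(tert-butyldimethylsilyl)oxy]methyl}-5-[(4E,6R)-6-methyl-6,7-bis(triethylsilyloxy)hepta-1,4-dien-2-yl]cyclohex-2-en-1-one F4. Bu4NF in THF then cleaves the benzyl–silicon bond and the activated silicon is lost from C3 (the known fluoride protodesilylation of alkenyl benzyldimethylsilanes), together with the O-silyl groups, rejoining the route at 16.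

3. Step 5. What may go wrong: erosion of branched regioselectivity (linear 1,4-diene formed by C–C bonding at the terminal alkyne carbon) or slow β-hydride elimination next to the quaternary carbon. Fallback, setting out from 7 and 3: the regiochemistry is fixed by cross-coupling instead. Markovnikov hydroiodination of 7 (Me3SiCl, NaI, H2O, MeCN, rt) gives 3-(1-iodoethenyl)cyclobutan-1-one F5. Palladium-catalysed linear allylic C–H acetoxylation of 3 (Pd(OAc)2, benzoquinone, DMSO/AcOH, 4 Å MS, 40 °C) gives (2E,4R)-4-methyl-4,5-bis(triethylsilyloxy)pent-2-en-1-yl acetate F6. Nickel-catalysed reductive cross-electrophile coupling of F5 with F6 (NiBr2(dme), 2,2′-bipyridine, Zn, DMA, rt) should join the vinyl carbon to the unhindered allyl terminus with the E alkene retained, and returns to 8.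

**Further compounds**

F1 | step 7 | (5R)-2-{[(tert-butyldimethylsilyl)oxy]methyl}-5-[(4E,6R)-6-methyl-6,7-bis(triethylsilyloxy)hepta-1,4-dien-2-yl]-3-(trimethylsilyl)cyclohex-2-en-1-one | C=C(C/C=C/[C@@](C)(O[Si](CC)(CC)CC)CO[Si](CC)(CC)CC)[C@H]1CC([Si](C)(C)C)=C(CO[Si](C)(C)C(C)(C)C)C(=O)C1
F2 | step 7 | (5S)-5-[(4E,6R)-6,7-dihydroxy-6-methylhepta-1,4-dien-2-yl]-2-(hydroxymethyl)cyclohex-2-en-1-one | C=C(C/C=C/[C@@](C)(O)CO)[C@H]1CC=C(CO)C(=O)C1
F3 | step 8 | benzyl{3-[(tert-butyldimethylsilyl)oxy]prop-1-yn-1-yl}dimethylsilane | CC(C)(C)[Si](C)(C)OCC#C[Si](C)(C)Cc1ccccc1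
F4 | step 8 | (5S)-3-(benzyldimethylsilyl)-2-{[(tert-butyldimethylsilyl)oxy]methyl}-5-[(4E,6R)-6-methyl-6,7-bis(triethylsilyloxy)hepta-1,4-dien-2-yl]cyclohex-2-en-1-one | C=C(C/C=C/[C@@](C)(O[Si](CC)(CC)CC)CO[Si](CC)(CC)CC)[C@@H]1CC([Si](C)(C)Cc2ccccc2)=C(CO[Si](C)(C)C(C)(C)C)C(=O)C1
F5 | step 5 | 3-(1-iodoethenyl)cyclobutan-1-one | C=C(I)C1CC(=O)C1
F6 | step 5 | (2E,4R)-4-methyl-4,5-bis(triethylsilyloxy)pent-2-en-1-yl acetate | CC(=O)OC/C=C/[C@@](C)(O[Si](CC)(CC)CC)CO[Si](CC)(CC)CC
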